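Follow one molecule of substrate and ask for its chance of still being free at the end.

| flask | substrate | coupling partner | free catalyst | remark | time |
|---|---|---|---|---|---|
| Saturday's | 1.3 M | 2.6 M | 15 mM | run made earlier |  |
| Wednesday's | 1.3 M | 2.6 M | 34 mM | run made earlier |  |
| south-west | 1.3 M | 2.60 M | 32 mM |  | 50 h |
| west | 1.3 M | 2.60 M | 13 mM |  | 50 h |
| north-east | 1.3 M | 2.60 M | 81 mM |  | 50 h |

| run | time / h | substrate / % | catalyst intermediate B / % | side product / % | target / % |
|---|---|---|---|---|---|
| Saturday's | 2.00 | 97.7 | 0.7 | 0 | 1.5 |
| Saturday's | 6.00 | 96.0 | 0.7 | 0.5 | 3.3 |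
| Saturday's | 12.0 | 92.7 | 0.5 | 0.1 | 6.1 |
| Saturday's | 20.0 | 89.6 | 0.8 | 0.2 | 9.0 |
| Saturday's | 25.0 | 87.7 | 1.4 | 0.1 | 10.6 |
| Wednesday's | 2.00 | 95.6 | 1.2 | 0 | 2.3 |
| Wednesday's | 4.00 | 93.0 | 1.2 | 0.1 | 5.0 |
| Wednesday's | 8.00 | 88.0 | 1.0 | 0.4 | 9.9 |
| Wednesday's | 12.0 | 84.0 | 1.7 | 0 | 13.7 |
| Wednesday's | 25.0 | 74.8 | 2.1 | 0.9 | 22.7 |

(scatter of a reading: 0.3 percentage points)

1. which of these there is most of at the end, counted by the substrate in it, south-west (substrate / target / catalyst intermediate B / side product)
2. which of these there is most of at the end, counted by the substrate in it, west (substrate / target / catalyst intermediate B / side product)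
3. which of these there is most of at the end, counted by the substrate in it, north-east (substrate / target / catalyst intermediate B / side product)
4. the largest of these amounts at the end, in percent of the substrate charged, south-west
5. the largest of these amounts at the end, in percent of the substrate charged, west
6. the largest of these amounts at the end, in percent of the substrate charged, north-east

- percentages count the substrate that a species holds: one side product counts as two

Minutes. The bench chemist opened: the earlier flasks differ in catalyst, which is 0.0115 of the substrate charge in Saturday's run and 0.0262 in Wednesday's. The kineticist proposed that a substrate molecule's risk at each moment goes with that fraction. Its survival would then be an exponential, and the exponent per unit of catalyst fraction, which she called the reach, should depend on the clock and not on the flask. She read it off the substrate columns. At 12.0 h Saturday's run gives 6.57 and Wednesday's 6.67; at 25.0 h they give 11.4 and 11.1.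

The bench chemist objected that the reach slows: the second window adds 0.698 of what the first gave. The kineticist agreed, and let each further window shrink by that ratio. This is an assumption, and it keeps the coupling partner charge as in those runs. Two windows on, she committed to 16.7 at 50 h for the reach, the negative logarithm of the substrate fraction left divided by the catalyst fraction.

So free substrate comes to 84.6 % in west, 66.3 % in south-west and 35.3 % in north-east. For north-east, the bench chemist set aside the catalyst charge as catalyst intermediate B, the resting state, which leaves target near 58.5 %, ahead of substrate.

The forecast, holding “That points to catalyst dying”, gave south-west 68.5 %, as substrate; west 84 %, as substrate; and north-east 53 %, as target, below the bench chemist's figure for north-east.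

The flasks gave south-west 66.0 %, as substrate; west 84.9 %, as substrate; and north-east 59.8 %, as target.

    substrate + free catalyst → catalyst intermediate A (k = 0.0550 L mol⁻¹ min⁻¹)
    catalyst intermediate A → catalyst intermediate B (k = 0.0920 min⁻¹)
    coupling partner + catalyst intermediate B → catalyst intermediate C (k = 0.0120 L mol⁻¹ min⁻¹)
    catalyst intermediate C ⇌ catalyst intermediate D (K = 0.750, k = 0.0970 min⁻¹)
    catalyst intermediate D → free catalyst + target (k = 0.0840 min⁻¹)
    target → over-reaction product (k = 1.10 × 10⁻⁶ min⁻¹)
    substrate + target → side product (k = 2.20 × 10⁻⁵ L mol⁻¹ min⁻¹)
    2 coupling partner → homo dimer (k = 5.80 × 10⁻⁴ L mol⁻¹ min⁻¹)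

In west, 8.1 % of the coupling partner remained at the end against 85 % of the substrate. Taken back from the flasks, the reach is 16.3 in west and 18.8 in north-east. The neighbour of west, with 0.65 M of coupling partner and the same catalyst fraction, would keep 84.6 % at a reach of 16.7, yet it holds 90 % free, a reach of 10.4.

All runs come from a simulation for substances that don't exist, and the scatter is random.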